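The number I carried was 4.11 × 10⁻⁵ M, a reading: the [J] in the grey run at its highest G reading. I called it the turning concentration.

| setting | grey | violet | flask |
|---|---|---|---|
| J | 1.0 × 10⁻⁴ M | 1.5 × 10⁻⁴ M | 2.0 × 10⁻⁴ M |
| remark | run made earlier | run made earlier |  |
| time |  |  | 6.0 min |

| run | time / min | G / % | J / % |
|---|---|---|---|
| grey | 1.00 | 3.5 | 94.5 |
| grey | 1.33 | 4.6 | 91.6 |
| grey | 2.00 | 8.0 | 83.4 |
| grey | 3.00 | 12.1 | 69.8 |
| grey | 5.00 | 17.3 | 41.1 |
| grey | 8.00 | 13.7 | 17.7 |
| violet | 1.00 | 4.1 | 92.9 |
| violet | 1.33 | 6.3 | 87.7 |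
| violet | 2.00 | 10.8 | 76.1 |
| violet | 3.00 | 16.5 | 54.0 |
| violet | 5.00 | 20.1 | 20.4 |
| violet | 8.00 | 12.6 | 5.8 |

(scatter of a reading: 0.3 percentage points)

- the moment within 6.0 min at which there is most G
- the amount of G, in percent of the J charged, at that time

- what was read earlier has a scatter of 0.3 percentage points, one standard deviation

I followed the grey run slowly. At 1.00 min it held 94.5% of J and 3.5% of G. Then the loss of J quickened as G grew, from 5.5 percentage points in the first minute to 14 points between 2.00 min and 3.00 min. G behaved as an intermediate. It had climbed to 17.3% at 5.00 min, but by 8.00 min, with [J] at 1.77 × 10⁻⁵ M, it had dropped to 13.7%.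

The violet run's highest G reading, 20.1% at 5.00 min, stood at [J] of 3.06 × 10⁻⁵ M. The readings on either side of it stood at 8.10 × 10⁻⁵ M and 8.70 × 10⁻⁶ M, and my number lies inside that span. So I assumed, as my own estimate, that the turn comes at about one [J] in these runs and in the new flask. In the new flask that is 20.6% of the charge. This gave me a level of J for the crest, not a time.

The forecast said “The reaction therefore looks autocatalytic, or at least induction-limited”, and it gave 3.7 min and 23.5%.

The flask gave 3.75 min and 23.7%, so the forecast held. At that moment J stood at 21.4%, which is 4.29 × 10⁻⁵ M, beside the 4.11 × 10⁻⁵ M read from the grey run.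

    J + G → 2 G (k = 180 /M/s)
    J → G (k = 5.20 × 10⁻⁴ /s)
    G → E (k = 0.00510 /s)
    J + G → D (k = 72.0 /M/s)

A neighbour flask was charged with 3.4 × 10⁻⁴ M of J and ran for the same 6.0 min. For it my number is 12.1% of the charge. At the end its J stood at 0.322%, or 1.09 × 10⁻⁶ M, far below the turning concentration. That placed the neighbour flask past its crest. It was: its G had reached 28.6% and stood at 12.8% at the end.

(The runs are simulated for an exercise; scatter was added.)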